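**Retrosynthetic overview**
1. Key disconnection (bonds made last): remove both geminal C-methyl groups from the cyclohexadienone ring. This reveals a fully aromatic, unsymmetrical diarylmethane whose trihydroxy ring (ring A) is dearomatised by double C-methylation.
2. Bond made first: the ring A–CH2 bond. It splits into phloroacetophenone (ring A, nucleophile) and the ortho-quinone methide of 2',6'-dihydroxy-4'-methoxyacetophenone (ring B), stored as its Mannich base.
3. One-carbon units: the bridge carbon comes from Eschenmoser's salt and the two quaternary methyl groups from MeI.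
4. Ring order: no ring is built. Both six-membered carbocycles are bought as arenes, ring B stays aromatic, and ring A becomes the dienone in the last step.

Assumption: the target has no stereocentre and no stereogenic double bond. It is achiral, and the SMILES shows one enol tautomer of a β-triketone, so no stereocontrol is needed.

**Step 1**
Reactants: 1 2',6'-dihydroxy-4'-methoxyacetophenone; 2 2',4',6'-trihydroxyacetophenone (phloroacetophenone)
Product: 5 1-[3-[(3-acetyl-2,4-dihydroxy-6-methoxyphenyl)methyl]-2,4,6-trihydroxyphenyl]ethanone (unsymmetrical diarylmethane), via Mannich base 3 (not isolated), via ortho-quinone methide 4 (not isolated)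
Conditions: 1 (1.1 equiv), [CH2=NMe2]I (1.0 equiv), MeCN, 0 °C to rt, 3 h; then 2 (3 equiv), NaOAc (1.2 equiv), 80 °C, 8 h
Reagents that add atoms: N,N-dimethylmethylideneammonium iodide (Eschenmoser's salt), C=[N+](C)C.[I-]
Why: Mannich aminomethylation at the only type of free ring position of 1 gives 3, which loses Me2NH on heating in the NaOAc/AcOH buffer to give ortho-quinone methide 4, and 4 is taken up in a Friedel–Crafts-type conjugate addition by the most nucleophilic arene in the flask, 2 (used in excess so that 5 is not alkylated a second time); no stereocentre is formed.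

**Step 2**
Reactants: 5 unsymmetrical diarylmethane
Product: 7 2-acetyl-6-[(3-acetyl-2,4-dihydroxy-6-methoxyphenyl)methyl]-3,5-dihydroxy-4,4-dimethylcyclohexa-2,5-dien-1-one (target), via C-methyl diarylmethane 6 (not isolated)
Conditions: NaOMe (5 equiv), MeI (2.3 equiv, in portions), MeOH, 0 °C to rt, 16 h; then cold 1 M HCl
Reagents that add atoms: iodomethane (MeI), CI
Why: Proposed new method: the closest known reaction type is the alkylative dearomatisation (geminal double C-methylation) of monomeric acylphloroglucinols with MeI/NaOMe, run here on the preassembled diarylmethane; ring A (three OH, para-OH pKa about 8) forms a di- or trianion that is far more C-nucleophilic than the chelated anion of methoxy ring B, its only free CH is methylated to give 6, the new methyl raises the nucleophilicity of that same carbon so the second MeI strikes there and breaks the aromaticity, and the acidic β-triketone enolate so formed is too stabilised to react on, while the bridge blocks the ring carbon at which the monomer is normally over-methylated; no stereocentre is formed.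

**Compound list**
1 | 2',6'-dihydroxy-4'-methoxyacetophenone | COc1cc(O)c(C(C)=O)c(O)c1 | starting material
2 | 2',4',6'-trihydroxyacetophenone (phloroacetophenone) | CC(=O)c1c(O)cc(O)cc1O | starting material
3 | 1-[3-[(dimethylamino)methyl]-2,6-dihydroxy-4-methoxyphenyl]ethanone (Mannich base) | COc1cc(O)c(C(C)=O)c(O)c1CN(C)C | intermediate
4 | 2-acetyl-3-hydroxy-5-methoxy-6-methylidenecyclohexa-2,4-dien-1-one (ortho-quinone methide) | C=C1C(=O)C(C(C)=O)=C(O)C=C1OC | intermediate
5 | 1-[3-[(3-acetyl-2,4-dihydroxy-6-methoxyphenyl)methyl]-2,4,6-trihydroxyphenyl]ethanone | COc1cc(O)c(C(C)=O)c(O)c1Cc1c(O)cc(O)c(C(C)=O)c1O | intermediate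
6 | 1-[3-[(3-acetyl-2,4-dihydroxy-6-methoxyphenyl)methyl]-2,4,6-trihydroxy-5-methylphenyl]ethanone | COc1cc(O)c(C(C)=O)c(O)c1Cc1c(O)c(C)c(O)c(C(C)=O)c1O | intermediate
7 | 2-acetyl-6-[(3-acetyl-2,4-dihydroxy-6-methoxyphenyl)methyl]-3,5-dihydroxy-4,4-dimethylcyclohexa-2,5-dien-1-one | COc1cc(O)c(C(C)=O)c(O)c1CC1=C(O)C(C)(C)C(O)=C(C(C)=O)C1=O | target

**Total step count:** 2. **Longest linear sequence:** 2.

**Steps most likely to fail**
The route has only two steps, so step 1 is judged once for each of its two stages.

1. Step 2.
   - Risk: MeI may strike the bridge-bearing carbon of ring A or the free CH of ring B. Prolonged alkali can also cut and rejoin the methylene bridge (retro-Michael scrambling into the two symmetrical dimers).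
   - Fallback: dearomatise before coupling. It sets out from 2 and comes back at 7. Compound 2 alone is treated with MeI (2.2 equiv) and NaOMe in MeOH to give 2-acetyl-3,5-dihydroxy-4,4-dimethylcyclohexa-2,5-dien-1-one (acetylfilicinic acid) F1. This then takes the place of 2 in the second stage of step 1. Its only free ring carbon adds to ortho-quinone methide 4 released from Mannich base 3 under the NaOAc buffer, where no strong base touches the finished bridge, and 7 forms directly.

2. Step 1, second stage (capture of 4).
   - Risk: 4 may be taken up by 1, by 3 or by product 5, giving the ring B homodimer and trimers.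
   - Fallback: form the bridge on a symmetrical system, where cross-selectivity does not arise, and break the symmetry afterwards. It sets out from 2 and comes back at 5. Two equivalents of 2 are joined by 37% aqueous formaldehyde (one equivalent) in 1% aqueous KOH at 0 °C to rt and acidified, giving 3,3'-methylenebis(2,4,6-trihydroxyacetophenone) F2. One of its two equivalent, non-chelated OH groups para to acetyl is then methylated with Me2SO4 (0.8 equiv) and K2CO3 in acetone. The mono-methylation is statistical, and unreacted material is recovered and recycled. The mono-ether is 5.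

3. Step 1, first stage (aminomethylation).
   - Risk: 1 may be aminomethylated twice, or the aminomethyl group may pass to 2 by retro-Mannich exchange in the hot second stage, which leads to the ring A homodimer.
   - Fallback: use no formaldehyde-level reagent and bring in the bridge carbon as a third C-methyl group. It sets out from 2 and comes back at 7. Compound 2 is C-methylated three times (MeI 3.3 equiv, NaOMe, MeOH) to 2-acetyl-3,5-dihydroxy-4,4,6-trimethylcyclohexa-2,5-dien-1-one F3. Oxidation with Ag2O and TEMPO (2,2,6,6-tetramethylpiperidin-1-oxyl) in toluene removes two hydrogens and gives 2-acetyl-3-hydroxy-4,4-dimethyl-6-methylidenecyclohex-2-ene-1,5-dione F4. This is generated in the presence of 1 (2 equiv) and is captured at the free ring carbon of 1 in a Friedel–Crafts-type conjugate addition to give 7.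

**Further compounds**
F1 | step 2 | 2-acetyl-3,5-dihydroxy-4,4-dimethylcyclohexa-2,5-dien-1-one (acetylfilicinic acid) | CC(=O)C1=C(O)C(C)(C)C(O)=CC1=O
F2 | step 1 | 3,3'-methylenebis(2,4,6-trihydroxyacetophenone) | CC(=O)c1c(O)cc(O)c(Cc2c(O)cc(O)c(C(C)=O)c2O)c1O
F3 | step 1 | 2-acetyl-3,5-dihydroxy-4,4,6-trimethylcyclohexa-2,5-dien-1-one | CC(=O)C1=C(O)C(C)(C)C(O)=C(C)C1=O
F4 | step 1 | 2-acetyl-3-hydroxy-4,4-dimethyl-6-methylidenecyclohex-2-ene-1,5-dione | C=C1C(=O)C(C(C)=O)=C(O)C(C)(C)C1=O
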